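The constants used here were drawn at random within sensible limits; the flask was simulated.

1.10 moles of J charged per mole of D and X together: this reagent ratio is the number to carry through this flask. Solid J dissolves to E, E adds to D and to X, D and X interconvert, E.D and E.X interconvert, and E stands in balance with L.

D 0.041 M; J 0.0902 M; X 0.041 M; time 8.0 h

1. the state of affairs at 8.0 h: stopped, and by what, or still going (for what has run out or reacted, a solid counts together with what of it has only dissolved) (forward and back rates have come level / all of D has reacted / E has run out first / it is still moving)
2. how much of the D and X together has reacted by 8.0 h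
3. how much E.D there is at 8.0 h, in percent of the D and X together charged
4. how much E.X there is at 8.0 h, in percent of the D and X together charged

    E + D → E.D (k1 = 0.300 L mol⁻¹ s⁻¹)
    E + X → E.X (k2 = 0.105 L mol⁻¹ s⁻¹)
    D ⇌ X (k3 = 0.00152 s⁻¹)
    J ⇌ E, rate k4*(cs4 - [E]) while solid is left; crystals form when [E] > cs4 (cs4 = 8.0 mM, k4 = 0.00192 s⁻¹)
    E ⇌ L (K5 = 1.16, k5 = 0.00211 s⁻¹)
    E.D ⇌ E.X (k6 = 0.00606 s⁻¹)

Two chemists dispute the flask. The first reads the rate constants: at equal concentrations of D and X, E adds to D 2.86 times as fast as to X, a selectivity factor that she takes for kinetic control, so she expects 74.1% of the product as E.D and the rest as E.X.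

The second asks first what the end state must be. E.D and E.X have the same energy, and their relaxation half-life of 0.953 min is far shorter than the 8.0 h of the run, so he expects thermodynamic control and a level pair.

My own reckoning goes with him. With the pair relaxed, J dissolved and the additions run to their end, each product stands at half of the lesser of the ratio and 1, which here gives 50.0% each. Then how fast? J dissolves at no more than 0.922 mM min⁻¹, so the whole charge needs at least 1.63 h, a floor that is shorter than the run. My hand reckoning stops there, without the tail of the last substrate.

The forecast takes the second side: all of D has reacted, 100% converted, 50% E.D and 50% E.X, on the ground that “E.D and E.X interconvert”.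

The flask gives: all of D has reacted, with 0% of D and 0% of X left, 100% converted, 50.0% E.D and 50.0% E.X.

The first chemist's view holds for the moment's traffic: at 0.941 h this flask's E was going to E.D 2.6 times as fast as to E.X. Yet at 0.800 h the pair stood at 22.2% of E.D and 21.6% of E.X. The ratio above 1 leaves this flask a surplus of 8.20 mM, which stands at the end as 0.00380 M of E and 0.00440 M of L. The neighbour flask with 0.023 M of J has a ratio of 0.280, making J the limiting reagent, and half of that is 14.0%; that flask ends with 14.0% E.D and 14.0% E.X.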